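**Strategy.** Everything rests on cutting the indane five-membered ring (C1 bearing the carbinol side chain, C2 the benzofuranyl group, C3 the 4-hydroxyphenyl group) at C7a–C1 and C2–C3. C7a is meta to both ring oxygens, out of reach of Friedel–Crafts chemistry, so it enters as an aryl bromide; an aroyl group at C1 makes C1 an enolate carbon and C2 an enone β-carbon. A 4-nitrophenyl ring stands in for the 4-hydroxyphenyl group and acidifies C3–H: a bromo diarylmethane adds to a dihydrobenzofuranyl chalcone and the enolate is arylated at palladium in the same flask, a formal [3+2] annulation that leaves three contiguous stereocentres all-trans.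

Key step: step 12

Abbreviations: Bn = benzyl; DBF = (2R,3R)-6-(benzyloxy)-2-[4-(benzyloxy)phenyl]-3-[3,5-bis(benzyloxy)phenyl]-2,3-dihydro-1-benzofuran-4-yl. Indane locants are those of the target (C1 side chain, C2 DBF, C3 aryl, oxygens at C4 and C6).

Assumption: 1, 4, 11 and 19 are taken as catalogue compounds.

Assumption: the antipode named for Rh2(R-PTAD)4 (step 8) is the one expected to give the drawn configuration; if the sense of induction is opposite, the mirror-image catalyst is used and nothing else changes.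

**Route**

Step 1
Reactants: 1 1,3-bis(benzyloxy)-5-bromobenzene
Product: 3 2-bromo-4,6-bis(benzyloxy)benzaldehyde, via aryl iminium chloride 2 (not isolated)
Conditions: POCl3, DMF, 0 → 80 °C; then H2O
Reagents that add atoms: N,N-dimethylformamide CN(C)C=O; water O
Why: Vilsmeier–Haack formylation should occur at the carbon para to one benzyloxy group and ortho to the other, next to bromine, as in the dimethoxy series, and the iminium salt is hydrolysed on work-up.

Step 2
Reactants: 3 2-bromo-4,6-bis(benzyloxy)benzaldehyde; 4 4-nitrophenylboronic acid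
Product: 6 1,5-bis(benzyloxy)-3-bromo-2-(4-nitrobenzyl)benzene, via tosylhydrazone 5 (not isolated)
Conditions: TsNHNH2, 1,4-dioxane, 80 °C; then 4, K2CO3, 110 °C
Reagents that add atoms: none
Why: Barluenga–Valdés metal-free reductive coupling of the tosylhydrazone with the boronic acid should give the diarylmethane with loss of sulfinate and N2 and leave the aryl C–Br bond untouched.

Step 3
Reactants: 3 2-bromo-4,6-bis(benzyloxy)benzaldehyde; 1 1,3-bis(benzyloxy)-5-bromobenzene (turned into 7 in the flask)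
Product: 8 rac-[2-bromo-4,6-bis(benzyloxy)phenyl][3,5-bis(benzyloxy)phenyl]methanol, via aryl Grignard reagent 7 (not isolated)
Conditions: Mg, THF, 40 °C; then 3, THF, 0 °C; H2O
Reagents that add atoms: none
Why: Grignard 1,2-addition to the aldehyde; the aryl bromide of 3 is inert to the arylmagnesium at 0 °C and the carbinol centre is erased in the next step.

Step 4
Reactants: 8 rac-[2-bromo-4,6-bis(benzyloxy)phenyl][3,5-bis(benzyloxy)phenyl]methanol
Product: 9 [2-bromo-4,6-bis(benzyloxy)phenyl][3,5-bis(benzyloxy)phenyl]methanone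
Conditions: MnO2, CH2Cl2, rt
Reagents that add atoms: none
Why: MnO2 oxidation of a doubly benzylic alcohol to the benzophenone.

Step 5
Reactants: 9 [2-bromo-4,6-bis(benzyloxy)phenyl][3,5-bis(benzyloxy)phenyl]methanone
Product: 10 [4-(benzyloxy)-2-bromo-6-hydroxyphenyl][3,5-bis(benzyloxy)phenyl]methanone
Conditions: BCl3 (1.1 equiv), CH2Cl2, −78 °C; then H2O
Reagents that add atoms: none
Why: Chelation-directed ether cleavage: BCl3 held between the carbonyl and the ortho ether oxygen should remove only that benzyl group at −78 °C.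

Step 6
Reactants: 10 [4-(benzyloxy)-2-bromo-6-hydroxyphenyl][3,5-bis(benzyloxy)phenyl]methanone; 11 1-(benzyloxy)-4-(chloromethyl)benzene
Product: 12 [4-(benzyloxy)-2-bromo-6-{[4-(benzyloxy)benzyl]oxy}phenyl][3,5-bis(benzyloxy)phenyl]methanone
Conditions: K2CO3, n-Bu4NI (cat.), DMF, 60 °C
Reagents that add atoms: none
Why: Williamson etherification of the hydrogen-bonded phenol installs the benzylic CH2 that becomes C2 of the dihydrobenzofuran.

Step 7
Reactants: 12 [4-(benzyloxy)-2-bromo-6-{[4-(benzyloxy)benzyl]oxy}phenyl][3,5-bis(benzyloxy)phenyl]methanone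
Product: 13 hydrazone of 12 (E/Z mixture)
Conditions: N2H4·H2O, AcOH (cat.), EtOH/THF, 90 °C, sealed tube
Reagents that add atoms: hydrazine NN
Why: Acid-catalysed condensation to the hydrazone, forced by heat because the benzophenone is di-ortho-substituted.

Step 8
Reactants: 13 hydrazone of 12
Product: 15 (2S,3R)-6-(benzyloxy)-2-[4-(benzyloxy)phenyl]-3-[3,5-bis(benzyloxy)phenyl]-4-bromo-2,3-dihydro-1-benzofuran, via diaryldiazomethane 14 (not isolated)
Conditions: MnO2, CH2Cl2, 0 °C; filter; Rh2(R-PTAD)4 (1 mol %), CH2Cl2, −20 °C → rt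
Reagents that add atoms: none
Why: Oxidation to the diazo compound and intramolecular 1,5 C–H insertion of the donor/donor rhodium carbene into the ether CH2 should close the furan ring cis, with C3 (and with it C2) set by the chiral carboxylate ligands.

Step 9
Reactants: 15 (2S,3R)-6-(benzyloxy)-2-[4-(benzyloxy)phenyl]-3-[3,5-bis(benzyloxy)phenyl]-4-bromo-2,3-dihydro-1-benzofuran
Product: 16 (2R,3R)-6-(benzyloxy)-2-[4-(benzyloxy)phenyl]-3-[3,5-bis(benzyloxy)phenyl]-4-bromo-2,3-dihydro-1-benzofuran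
Conditions: CF3CO2H (cat.), CH2Cl2, 0 °C → rt
Reagents that add atoms: none
Why: Acid-mediated epimerization at C2 through reversible ionization of the 4-alkoxybenzylic C2–O bond should give the more stable trans isomer while C3 is untouched.

Step 10
Reactants: 16 (2R,3R)-6-(benzyloxy)-2-[4-(benzyloxy)phenyl]-3-[3,5-bis(benzyloxy)phenyl]-4-bromo-2,3-dihydro-1-benzofuran
Product: 18 (2R,3R)-6-(benzyloxy)-2-[4-(benzyloxy)phenyl]-3-[3,5-bis(benzyloxy)phenyl]-2,3-dihydro-1-benzofuran-4-carbaldehyde, via aryllithium 17 (not isolated)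
Conditions: n-BuLi, THF, −78 °C; DMF; then H2O
Reagents that add atoms: N,N-dimethylformamide CN(C)C=O
Why: Bromine–lithium exchange followed by Bouveault formylation; exchange is faster than any benzylic deprotonation at −78 °C.

Step 11
Reactants: 18 DBF-carbaldehyde; 19 1-[4-(benzyloxy)phenyl]ethan-1-one
Product: 21 (E)-1-[4-(benzyloxy)phenyl]-3-DBF-prop-2-en-1-one, via aldol adduct 20 (not isolated)
Conditions: KOH, EtOH/THF, rt
Reagents that add atoms: none
Why: Claisen–Schmidt condensation; E1cB dehydration of the aldol should give the E-enone.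

Step 12
Reactants: 21 (E)-1-[4-(benzyloxy)phenyl]-3-DBF-prop-2-en-1-one; 6 1,5-bis(benzyloxy)-3-bromo-2-(4-nitrobenzyl)benzene
Product: 23 [4-(benzyloxy)phenyl][(1S,2R,3S)-4,6-bis(benzyloxy)-2-DBF-3-(4-nitrophenyl)-2,3-dihydro-1H-inden-1-yl]methanone, via Michael adduct 22 (not isolated)
Conditions: O-allyl-N-(9-anthracenylmethyl)cinchonidinium or -cinchoninium bromide (10 mol %, whichever pseudo-enantiomer delivers the drawn configuration), Cs2CO3 (2.5 equiv), toluene, −20 °C; then Pd(OAc)2 (5 mol %), XPhos (10 mol %), 90 °C, argon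
Reagents that add atoms: none
Why: Carbonate deprotonates the nitro-activated benzhydryl C–H of 6 and the chiral ammonium ion pair adds to the enone β-carbon of 21 (bond C2–C3, Michael addition); zerovalent palladium then inserts into the C–Br bond and reductive elimination from the arylpalladium enolate closes bond C7a–C1 (Buchwald–Hartwig–Miura ketone α-arylation). The closest known types are the phase-transfer-catalysed asymmetric Michael addition of carbon acids to chalcones and the intramolecular palladium-catalysed α-arylation of ketones, run here in tandem as a formal [3+2] annulation. The five-membered ring closes by C–C reductive elimination from a six-membered palladacycle (aryl and C-bound enolate on palladium), a 5-exo-type closure onto the enolate carbon. C2 is set in the conjugate addition by the chiral cation (catalyst control over the resident dihydrobenzofuran), whereas C1 (α to the ketone) and C3 (4-nitrobenzylic) stay acidic under carbonate and should settle to the all-trans arrangement by equilibration. The step needs 1,4- over 1,2-addition (soft, delocalized carbanion), complete addition before palladium is admitted (so that 6 is not arylated intermolecularly) and C-arylation of the enolate in preference to O-arylation or fluorene formation by C–H arylation (five-ring C–C closure, carbonate without carboxylate additive).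

Step 13
Reactants: 23 nitro ketone
Product: 24 [(1S,2R,3S)-3-(4-aminophenyl)-4,6-bis(benzyloxy)-2-DBF-2,3-dihydro-1H-inden-1-yl][4-(benzyloxy)phenyl]methanone
Conditions: Zn, AcOH, THF, rt
Reagents that add atoms: none
Why: Dissolving-metal reduction of the nitro group should spare benzyl ethers, the aryl ketone and the dihydrofuran; C3 loses its acidity and is now fixed.

Step 14
Reactants: 24 amino ketone
Product: 26 [4-(benzyloxy)phenyl][(1S,2R,3S)-4,6-bis(benzyloxy)-2-DBF-3-(4-hydroxyphenyl)-2,3-dihydro-1H-inden-1-yl]methanone, via arenediazonium hydrogen sulfate 25 (not isolated)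
Conditions: NaNO2, aq. H2SO4, THF, 0 °C; then Cu(NO3)2, Cu2O (cat.), H2O, rt
Reagents that add atoms: water O
Why: Diazotization and copper-mediated hydroxydediazoniation (Sandmeyer type) at room temperature unveil the 4-hydroxyphenyl ring without the hot acid of the classical hydrolysis.

Step 15
Reactants: 26 phenol ketone
Product: 27 (S)-[4-(benzyloxy)phenyl][(1S,2R,3S)-4,6-bis(benzyloxy)-2-DBF-3-(4-hydroxyphenyl)-2,3-dihydro-1H-inden-1-yl]methanol
Conditions: 2-methyl-CBS-oxazaborolidine (20 mol %, as the single enantiomer that gives 27), BH3·SMe2 (3 equiv), THF, −20 → 0 °C; then H2O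
Reagents that add atoms: none
Why: Corey–Bakshi–Shibata reduction should give the (S)-carbinol by reagent control (aryl as the large group), the same sense the Felkin–Anh model predicts with the fused arene carbon C7a as the large substituent on C1.

Step 16
Reactants: 27 heptabenzyl ether carbinol
Product: 28 (1S,2R,3S)-2-[(2R,3R)-3-(3,5-dihydroxyphenyl)-6-hydroxy-2-(4-hydroxyphenyl)-2,3-dihydro-1-benzofuran-4-yl]-1-[(S)-hydroxy(4-hydroxyphenyl)methyl]-3-(4-hydroxyphenyl)-2,3-dihydro-1H-indene-4,6-diol (CNP0175860.1)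
Conditions: H2 (1 atm), Pd/C, EtOAc/MeOH, rt
Reagents that add atoms: none
Why: Neutral hydrogenolysis of the seven benzyl ethers at 1 atm should leave the benzylic carbinol and the benzylic O–C2 bond of the dihydrofuran intact, as in debenzylations of flavan-3-ols.

**Compound list**

1 | 1,3-bis(benzyloxy)-5-bromobenzene | Brc1cc(OCc9ccccc9)cc(OCc9ccccc9)c1 | starting material
2 | N-[2-bromo-4,6-bis(benzyloxy)benzylidene]-N-methylmethanaminium chloride | C[N+](C)=Cc1c(Br)cc(OCc9ccccc9)cc1OCc9ccccc9.[Cl-] | intermediate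
3 | 2-bromo-4,6-bis(benzyloxy)benzaldehyde | O=Cc1c(Br)cc(OCc9ccccc9)cc1OCc9ccccc9 | intermediate
4 | 4-nitrophenylboronic acid | OB(O)c1ccc(cc1)[N+](=O)[O-] | starting material
5 | (E)-N'-[2-bromo-4,6-bis(benzyloxy)benzylidene]-4-methylbenzenesulfonohydrazide | Cc1ccc(cc1)S(=O)(=O)N/N=C/c1c(Br)cc(OCc9ccccc9)cc1OCc9ccccc9 | intermediate
6 | 1,5-bis(benzyloxy)-3-bromo-2-(4-nitrobenzyl)benzene | [O-][N+](=O)c1ccc(Cc2c(Br)cc(OCc9ccccc9)cc2OCc9ccccc9)cc1 | intermediate
7 | 3,5-bis(benzyloxy)phenylmagnesium bromide | Br[Mg]c1cc(OCc9ccccc9)cc(OCc9ccccc9)c1 | intermediate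
8 | rac-[2-bromo-4,6-bis(benzyloxy)phenyl][3,5-bis(benzyloxy)phenyl]methanol | OC(c1cc(OCc9ccccc9)cc(OCc9ccccc9)c1)c1c(Br)cc(OCc9ccccc9)cc1OCc9ccccc9 | intermediate
9 | [2-bromo-4,6-bis(benzyloxy)phenyl][3,5-bis(benzyloxy)phenyl]methanone | O=C(c1cc(OCc9ccccc9)cc(OCc9ccccc9)c1)c1c(Br)cc(OCc9ccccc9)cc1OCc9ccccc9 | intermediate
10 | [4-(benzyloxy)-2-bromo-6-hydroxyphenyl][3,5-bis(benzyloxy)phenyl]methanone | O=C(c1cc(OCc9ccccc9)cc(OCc9ccccc9)c1)c1c(Br)cc(OCc9ccccc9)cc1O | intermediate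
11 | 1-(benzyloxy)-4-(chloromethyl)benzene | ClCc1ccc(OCc9ccccc9)cc1 | starting material
12 | [4-(benzyloxy)-2-bromo-6-{[4-(benzyloxy)benzyl]oxy}phenyl][3,5-bis(benzyloxy)phenyl]methanone | O=C(c1cc(OCc9ccccc9)cc(OCc9ccccc9)c1)c1c(Br)cc(OCc9ccccc9)cc1OCc8ccc(OCc9ccccc9)cc8 | intermediate
13 | hydrazone of 12 (E/Z mixture) | NN=C(c1cc(OCc9ccccc9)cc(OCc9ccccc9)c1)c1c(Br)cc(OCc9ccccc9)cc1OCc8ccc(OCc9ccccc9)cc8 | intermediate
14 | [4-(benzyloxy)-2-bromo-6-{[4-(benzyloxy)benzyl]oxy}phenyl][3,5-bis(benzyloxy)phenyl]diazomethane | [N-]=[N+]=C(c1cc(OCc9ccccc9)cc(OCc9ccccc9)c1)c1c(Br)cc(OCc9ccccc9)cc1OCc8ccc(OCc9ccccc9)cc8 | intermediate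
15 | (2S,3R)-6-(benzyloxy)-2-[4-(benzyloxy)phenyl]-3-[3,5-bis(benzyloxy)phenyl]-4-bromo-2,3-dihydro-1-benzofuran (cis) | Brc1cc(OCc9ccccc9)cc2c1[C@@H](c1cc(OCc9ccccc9)cc(OCc9ccccc9)c1)[C@@H](c1ccc(OCc9ccccc9)cc1)O2 | intermediate
16 | (2R,3R)-6-(benzyloxy)-2-[4-(benzyloxy)phenyl]-3-[3,5-bis(benzyloxy)phenyl]-4-bromo-2,3-dihydro-1-benzofuran (trans) | Brc1cc(OCc9ccccc9)cc2c1[C@@H](c1cc(OCc9ccccc9)cc(OCc9ccccc9)c1)[C@H](c1ccc(OCc9ccccc9)cc1)O2 | intermediate
17 | 4-lithio derivative of 16 (DBF-lithium) | [Li]c1cc(OCc9ccccc9)cc2c1[C@@H](c1cc(OCc9ccccc9)cc(OCc9ccccc9)c1)[C@H](c1ccc(OCc9ccccc9)cc1)O2 | intermediate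
18 | (2R,3R)-6-(benzyloxy)-2-[4-(benzyloxy)phenyl]-3-[3,5-bis(benzyloxy)phenyl]-2,3-dihydro-1-benzofuran-4-carbaldehyde | O=Cc1cc(OCc9ccccc9)cc2c1[C@@H](c1cc(OCc9ccccc9)cc(OCc9ccccc9)c1)[C@H](c1ccc(OCc9ccccc9)cc1)O2 | intermediate
19 | 1-[4-(benzyloxy)phenyl]ethan-1-one | CC(=O)c1ccc(OCc9ccccc9)cc1 | starting material
20 | 1-[4-(benzyloxy)phenyl]-3-DBF-3-hydroxypropan-1-one (carbinol centre unassigned) | O=C(CC(O)c1cc(OCc9ccccc9)cc2c1[C@@H](c1cc(OCc9ccccc9)cc(OCc9ccccc9)c1)[C@H](c1ccc(OCc9ccccc9)cc1)O2)c1ccc(OCc9ccccc9)cc1 | intermediate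
21 | (E)-1-[4-(benzyloxy)phenyl]-3-DBF-prop-2-en-1-one | O=C(/C=C/c1cc(OCc9ccccc9)cc2c1[C@@H](c1cc(OCc9ccccc9)cc(OCc9ccccc9)c1)[C@H](c1ccc(OCc9ccccc9)cc1)O2)c1ccc(OCc9ccccc9)cc1 | intermediate
22 | (3S)-1-[4-(benzyloxy)phenyl]-4-[2-bromo-4,6-bis(benzyloxy)phenyl]-3-DBF-4-(4-nitrophenyl)butan-1-one (C4 epimers) | [O-][N+](=O)c1ccc(C(c2c(Br)cc(OCc9ccccc9)cc2OCc9ccccc9)[C@H](CC(=O)c2ccc(OCc9ccccc9)cc2)c2cc(OCc9ccccc9)cc3c2[C@@H](c2cc(OCc9ccccc9)cc(OCc9ccccc9)c2)[C@H](c2ccc(OCc9ccccc9)cc2)O3)cc1 | intermediate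
23 | [4-(benzyloxy)phenyl][(1S,2R,3S)-4,6-bis(benzyloxy)-2-DBF-3-(4-nitrophenyl)-2,3-dihydro-1H-inden-1-yl]methanone | [O-][N+](=O)c1ccc([C@H]2c3c(OCc9ccccc9)cc(OCc9ccccc9)cc3[C@@H](C(=O)c3ccc(OCc9ccccc9)cc3)[C@@H]2c2cc(OCc9ccccc9)cc3c2[C@@H](c2cc(OCc9ccccc9)cc(OCc9ccccc9)c2)[C@H](c2ccc(OCc9ccccc9)cc2)O3)cc1 | intermediate
24 | [(1S,2R,3S)-3-(4-aminophenyl)-4,6-bis(benzyloxy)-2-DBF-2,3-dihydro-1H-inden-1-yl][4-(benzyloxy)phenyl]methanone | Nc1ccc([C@H]2c3c(OCc9ccccc9)cc(OCc9ccccc9)cc3[C@@H](C(=O)c3ccc(OCc9ccccc9)cc3)[C@@H]2c2cc(OCc9ccccc9)cc3c2[C@@H](c2cc(OCc9ccccc9)cc(OCc9ccccc9)c2)[C@H](c2ccc(OCc9ccccc9)cc2)O3)cc1 | intermediate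
25 | arenediazonium hydrogen sulfate of 24 | N#[N+]c1ccc([C@H]2c3c(OCc9ccccc9)cc(OCc9ccccc9)cc3[C@@H](C(=O)c3ccc(OCc9ccccc9)cc3)[C@@H]2c2cc(OCc9ccccc9)cc3c2[C@@H](c2cc(OCc9ccccc9)cc(OCc9ccccc9)c2)[C@H](c2ccc(OCc9ccccc9)cc2)O3)cc1.OS(=O)(=O)[O-] | intermediate
26 | [4-(benzyloxy)phenyl][(1S,2R,3S)-4,6-bis(benzyloxy)-2-DBF-3-(4-hydroxyphenyl)-2,3-dihydro-1H-inden-1-yl]methanone | Oc1ccc([C@H]2c3c(OCc9ccccc9)cc(OCc9ccccc9)cc3[C@@H](C(=O)c3ccc(OCc9ccccc9)cc3)[C@@H]2c2cc(OCc9ccccc9)cc3c2[C@@H](c2cc(OCc9ccccc9)cc(OCc9ccccc9)c2)[C@H](c2ccc(OCc9ccccc9)cc2)O3)cc1 | intermediate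
27 | (S)-[4-(benzyloxy)phenyl][(1S,2R,3S)-4,6-bis(benzyloxy)-2-DBF-3-(4-hydroxyphenyl)-2,3-dihydro-1H-inden-1-yl]methanol | Oc1ccc([C@H]2c3c(OCc9ccccc9)cc(OCc9ccccc9)cc3[C@@H]([C@H](O)c3ccc(OCc9ccccc9)cc3)[C@@H]2c2cc(OCc9ccccc9)cc3c2[C@@H](c2cc(OCc9ccccc9)cc(OCc9ccccc9)c2)[C@H](c2ccc(OCc9ccccc9)cc2)O3)cc1 | intermediate
28 | (1S,2R,3S)-2-[(2R,3R)-3-(3,5-dihydroxyphenyl)-6-hydroxy-2-(4-hydroxyphenyl)-2,3-dihydro-1-benzofuran-4-yl]-1-[(S)-hydroxy(4-hydroxyphenyl)methyl]-3-(4-hydroxyphenyl)-2,3-dihydro-1H-indene-4,6-diol | Oc1ccc([C@H]2c3c(O)cc(O)cc3[C@@H]([C@H](O)c3ccc(O)cc3)[C@@H]2c2cc(O)cc3c2[C@@H](c2cc(O)cc(O)c2)[C@H](c2ccc(O)cc2)O3)cc1 | target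

**Totals**

Total step count: 16. Longest linear sequence: 15 steps (1, 3–16).

**Steps most likely to fail**

Step 12. What may go wrong: the chiral ion pair may fail to override the facial bias of the resident dihydrobenzofuran in the conjugate addition; retro-Michael cleavage at the temperature of ring closure may erode the benzylic C2 centre; palladium may close a fluorene by C–H arylation instead of arylating the enolate. The fallback sets out from aldehyde 18 (and 6) and comes back at ketone 22, which is then isolated and cyclized to 23 with Pd(OAc)2, XPhos and K3PO4 at 60 °C. Wittig homologation of 18 with (triphenylphosphoranylidene)acetaldehyde should give the (E)-enal F1. Iminium catalysis with a diphenylprolinol trimethylsilyl ether and LiOAc at 0 °C should add 6 to its β-carbon under covalent catalyst control to give the aldehyde F2. Addition of 4-(benzyloxy)phenylboronic acid catalysed by [RhCl(cod)]2 should give the secondary alcohol F3, and Dess–Martin oxidation returns 22.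

Step 8 (with step 7). What may go wrong: hydrazone formation on the di-ortho-substituted benzophenone may stall, and the hindered carbene may form azine or attack an arene instead of inserting into the ether C–H bond. The fallback sets out from phenol 10 and comes back at 16. NaBH4 should give the diol F4, and 4-methylbenzenesulfinic acid should exchange the benzylic hydroxyl to give the sulfone F5. Cs2CO3 then releases the ortho-quinone methide, which should undergo [4+1] annulation with the ylide of the chiral sulfonium salt F6 (from 11 and (2R,5R)-2,5-dimethylthiolane, or its antipode if the sense is opposite) to give the trans-dihydrobenzofuran 16 directly.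

Step 16. What may go wrong: over-reduction, that is hydrogenolysis of the benzylic C–OH bond once the para-phenol is free, or of the benzylic O–C2 bond of the dihydrofuran. The fallback sets out from ketone 26 and comes back at 28. The benzyl ethers are removed before the reduction and without hydrogen, with BCl3 and pentamethylbenzene in CH2Cl2 at −78 °C, while the side chain is still a deactivating ketone, to give the octaphenol ketone F7. NaBH4 with CeCl3 in MeOH at −40 °C under Felkin–Anh control should then give 28.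

Further compounds
F1 | step 12 | (E)-3-DBF-prop-2-enal | O=C/C=C/c1cc(OCc9ccccc9)cc2c1[C@@H](c1cc(OCc9ccccc9)cc(OCc9ccccc9)c1)[C@H](c1ccc(OCc9ccccc9)cc1)O2
F2 | step 12 | (3S)-4-[2-bromo-4,6-bis(benzyloxy)phenyl]-3-DBF-4-(4-nitrophenyl)butanal (C4 epimers) | [O-][N+](=O)c1ccc(C(c2c(Br)cc(OCc9ccccc9)cc2OCc9ccccc9)[C@H](CC=O)c2cc(OCc9ccccc9)cc3c2[C@@H](c2cc(OCc9ccccc9)cc(OCc9ccccc9)c2)[C@H](c2ccc(OCc9ccccc9)cc2)O3)cc1
F3 | step 12 | (3S)-1-[4-(benzyloxy)phenyl]-4-[2-bromo-4,6-bis(benzyloxy)phenyl]-3-DBF-4-(4-nitrophenyl)butan-1-ol (C1 and C4 epimers) | [O-][N+](=O)c1ccc(C(c2c(Br)cc(OCc9ccccc9)cc2OCc9ccccc9)[C@H](CC(O)c2ccc(OCc9ccccc9)cc2)c2cc(OCc9ccccc9)cc3c2[C@@H](c2cc(OCc9ccccc9)cc(OCc9ccccc9)c2)[C@H](c2ccc(OCc9ccccc9)cc2)O3)cc1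
F4 | step 8 | rac-[4-(benzyloxy)-2-bromo-6-hydroxyphenyl][3,5-bis(benzyloxy)phenyl]methanol | OC(c1cc(OCc9ccccc9)cc(OCc9ccccc9)c1)c1c(Br)cc(OCc9ccccc9)cc1O
F5 | step 8 | rac-5-(benzyloxy)-3-bromo-2-{[3,5-bis(benzyloxy)phenyl](4-methylbenzenesulfonyl)methyl}phenol | Cc1ccc(cc1)S(=O)(=O)C(c1cc(OCc9ccccc9)cc(OCc9ccccc9)c1)c1c(Br)cc(OCc9ccccc9)cc1O
F6 | step 8 | (2R,5R)-1-[4-(benzyloxy)benzyl]-2,5-dimethylthiolan-1-ium chloride | C[C@@H]1CC[C@@H](C)[S+]1Cc1ccc(OCc9ccccc9)cc1.[Cl-]
F7 | step 16 | [(1S,2R,3S)-2-[(2R,3R)-3-(3,5-dihydroxyphenyl)-6-hydroxy-2-(4-hydroxyphenyl)-2,3-dihydro-1-benzofuran-4-yl]-4,6-dihydroxy-3-(4-hydroxyphenyl)-2,3-dihydro-1H-inden-1-yl](4-hydroxyphenyl)methanone | Oc1ccc([C@H]2c3c(O)cc(O)cc3[C@@H](C(=O)c3ccc(O)cc3)[C@@H]2c2cc(O)cc3c2[C@@H](c2cc(O)cc(O)c2)[C@H](c2ccc(O)cc2)O3)cc1
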